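**Plan**
Numbering: C1 is the lactone carbonyl carbon and C30 the OCH2 carbon. The 31-membered ring holds one ester and 29 identical CH2 groups (C2 to C30), so 15 neighbouring ring carbons can be brought in as one preformed 15-membered carbocycle.
Retrosynthesis: unsaturation is put back at C11–C12 and C26–C27 and these two bonds are cut. This takes out C12 to C26 as a cycloalkene and leaves C1 to C11, C27 to C30 and the ring oxygen as a 16-membered unsaturated lactone.
Forward: cyclopentadecanone 1 is reduced to the alcohol 2, tosylated to 3 and eliminated to cyclopentadecene 4. Ring-expansion olefin metathesis then splices 4 into purchased habanolide 5, closing the only new ring (the 31-membered dienolide 6) and forming both skeletal bonds at once. Hydrogenation gives the target 7.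
Stereochemistry: the target has no stereocentre, and the E/Z geometry of the alkenes in 4, 5 and 6 is erased by the last step.

Key step: step 4

Remark on the chemistry: commercial habanolide is treated as its main constituent 5; the Z and 13-ene isomers in technical material, and the Z isomers of 4 and 6, carry the same atoms through step 4 and converge on 7 in step 5, so E/Z mixtures are drawn as E.

**Step 1**
Reactants: 1 cyclopentadecanone
Product: 2 cyclopentadecanol
Conditions: NaBH4, MeOH/THF, 0 °C to rt; aq. NH4Cl
Reagents that add atoms: none
Why: Borohydride reduction of an unhindered dialkyl ketone (NaBH4 carbonyl reduction) is general, and the carbinol carbon of the symmetric ring is not a stereocentre.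

**Step 2**
Reactants: 2 cyclopentadecanol
Product: 3 cyclopentadecyl 4-methylbenzenesulfonate
Conditions: TsCl, pyridine, DMAP (cat.), CH2Cl2, 0 °C to rt
Reagents that add atoms: p-toluenesulfonyl chloride (TsCl), Cc1ccc(cc1)S(=O)(=O)Cl
Why: Tosylation of a secondary alcohol with pyridine as base and DMAP as transfer catalyst turns the hydroxyl into a leaving group and touches nothing else in the hydrocarbon ring.

**Step 3**
Reactants: 3 cyclopentadecyl 4-methylbenzenesulfonate
Product: 4 (E)-cyclopentadecene (E-rich E/Z mixture drawn as E)
Conditions: KOtBu, DMSO, rt to 50 °C; hexane extraction, SiO2 filtration
Reagents that add atoms: none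
Why: E2 elimination of a secondary tosylate with the bulky, poorly nucleophilic KOtBu in DMSO should outrun substitution, and because all ring CH2 groups are equivalent neither the direction of elimination nor any base-induced alkene migration can give a different compound.

**Step 4**
Reactants: 4 (E)-cyclopentadecene; 5 (12E)-oxacyclohexadec-12-en-2-one (habanolide)
Product: 6 (12E,27E)-oxacyclohentriaconta-12,27-dien-2-one
Conditions: second-generation Grubbs catalyst RuCl2(H2IMes)(PCy3)(=CHPh) (2 mol%), 1,4-benzoquinone (10 mol%), lactone in fourfold molar excess over the cycloalkene, CH2Cl2, about 0.1 M total alkene, 40 °C, Ar; ethyl vinyl ether quench, SiO2 plug; Kugelrohr removal of the two monomer rings, then SiO2 chromatography; all other fractions recycled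
Reagents that add atoms: none
Why: A 14-electron ruthenium alkylidene adds across the ring alkene of 4 or 5 to a ruthenacyclobutane, which cycloreverts to an open chain ending in Ru=CH; this chain end opens the other ring in the same way, making the first new alkene (C11=C12 or C26=C27), and the resulting chain-end alkylidene then attacks the alkene at the tail of its own chain to make the second one and release the ring with every atom of both partners retained. The closest known reaction type is ring-expansion metathesis under ring-chain equilibrium, as in the cyclodepolymerisation and entropy-driven ring-opening polymerisation of unstrained macrocyclic alkenes and unsaturated macrolides. The 31-membered ring therefore closes by intramolecular back-biting metathesis of a chain-end alkylidene onto an internal alkene, a strain-free macrocyclisation in which both new alkenes become endocyclic. No stereocentre is formed; the alkene geometry is thermodynamic (E-rich) and without consequence. The step needs 1:1 cross-insertion over monomer rings, homodimers and larger rings, which rests on three settings: a total alkene concentration just below the onset of linear polymer (not high dilution, which would return mainly 4 and 5), a fourfold excess of the cheap lactone 5 so that 6 is practically the only non-volatile ring with one ester (hydrocarbon rings are less polar, diolides more polar, 5 distils off), and the reversibility of metathesis, which lets every fraction other than 6 go back into the next equilibration. It also needs the alkenes to stay in place, because migration followed by metathesis would change the ring size by single carbons; 1,4-benzoquinone, 40 °C and the ethyl vinyl ether quench before any concentration should secure this.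

**Step 5**
Reactants: 6 (12E,27E)-oxacyclohentriaconta-12,27-dien-2-one
Product: 7 oxacyclohentriacontan-2-one (triacontan-30-olide)
Conditions: H2 (1 atm), 10% Pd/C, EtOAc/THF, rt; recrystallisation
Reagents that add atoms: none
Why: Heterogeneous catalytic hydrogenation over Pd/C saturates isolated 1,2-disubstituted alkenes without touching a lactone, so every geometric and positional alkene isomer of 6 converges on the one saturated ring.

**Compound list**
1 | cyclopentadecanone | O=C1CCCCCCCCCCCCCC1 | starting material
2 | cyclopentadecanol | OC1CCCCCCCCCCCCCC1 | intermediate
3 | cyclopentadecyl 4-methylbenzenesulfonate | Cc1ccc(cc1)S(=O)(=O)OC1CCCCCCCCCCCCCC1 | intermediate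
4 | (E)-cyclopentadecene (E-rich E/Z mixture, drawn as E) | C1CCCCCC/C=C/CCCCCC1 | intermediate
5 | habanolide, (12E)-oxacyclohexadec-12-en-2-one | O=C1CCCCCCCCC/C=C/CCCO1 | starting material
6 | (12E,27E)-oxacyclohentriaconta-12,27-dien-2-one, (11E,26E)-triaconta-11,26-dien-30-olide | O=C1CCCCCCCCC/C=C/CCCCCCCCCCCCC/C=C/CCCO1 | intermediate
7 | oxacyclohentriacontan-2-one, triacontan-30-olide | O=C1CCCCCCCCCCCCCCCCCCCCCCCCCCCCCO1 | target

Total step count: 5
Longest linear sequence: 5 steps (1 → 2 → 3 → 4 → 6 → 7); 5 is purchased and enters in step 4.

**Steps most likely to fail**

Step 4. The ring-chain equilibrium may place too little material in the two-unit cross ring. Alkene migration ahead of metathesis may shift ring sizes by single carbons. Rings with one ester but different size may fail to separate.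
Fallback (sets out from 5, returns at 7): the statistical insertion is given up for a directed joining of two 15-carbon chains. Hydrogenation of 5 (H2, 10% Pd/C, EtOAc) should give pentadecan-15-olide F1. One part of it is opened with HBr in acetic acid to 15-bromopentadecanoic acid F2, which is heated with PPh3 in MeCN to give (14-carboxytetradecyl)triphenylphosphonium bromide F3. Another part of the saturated lactone is half-reduced with i-Bu2AlH (CH2Cl2, −78 °C) to 15-hydroxypentadecanal F4. Two equivalents of NaN(SiMe3)2 in THF convert the phosphonium salt into the ylide sodium 15-(triphenylphosphoranylidene)pentadecanoate F5, whose Wittig reaction with the hydroxy aldehyde should give, after acidic work-up, (15Z)-30-hydroxytriacont-15-enoic acid F6. Yamaguchi macrolactonisation (2,4,6-trichlorobenzoyl chloride, Et3N, THF; slow addition to DMAP in toluene at reflux, high dilution) runs through (15Z)-30-hydroxytriacont-15-enoic 2,4,6-trichlorobenzoic anhydride F7 to (15Z)-triacont-15-en-30-olide F8, and hydrogenation of this lactone over Pd/C leads back to the route at 7.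

Step 3. Substitution by alkoxide or solvent, or incomplete elimination of the conformationally mobile tosylate, may lower the supply of the cycloalkene.
Fallback (sets out from 2, returns at 4): the base-induced elimination is replaced by a thermal syn-elimination that needs neither the tosylate nor a strong base. Alcohol 2 is heated with methyl N-(triethylammoniosulfonyl)carbamate (Burgess reagent) in toluene at 60 to 80 °C, and the salt formed in the flask, triethylammonium cyclopentadecyl N-(methoxycarbonyl)sulfamate F9, should collapse to 4.

Step 5. Hydrogen uptake may stall when the sparingly soluble, waxy product coats the catalyst or when ruthenium and quinone residues poison it, leaving partly unsaturated lactone that does not separate from the product.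
Fallback (sets out from 6, returns at 7): reduction with diimide generated in the flask from 4-methylbenzenesulfonohydrazide and NaOAc in DME/water at reflux. This metal-free concerted hydrogen transfer is indifferent to catalyst poisons and leaves the lactone alone; no new compound lies on the way.

**Further compounds**
F1 | step 4 | pentadecan-15-olide (oxacyclohexadecan-2-one) | O=C1CCCCCCCCCCCCCCO1
F2 | step 4 | 15-bromopentadecanoic acid | OC(=O)CCCCCCCCCCCCCCBr
F3 | step 4 | (14-carboxytetradecyl)triphenylphosphonium bromide | OC(=O)CCCCCCCCCCCCCC[P+](c1ccccc1)(c1ccccc1)c1ccccc1.[Br-]
F4 | step 4 | 15-hydroxypentadecanal | O=CCCCCCCCCCCCCCCO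
F5 | step 4 | sodium 15-(triphenylphosphoranylidene)pentadecanoate | [Na+].[O-]C(=O)CCCCCCCCCCCCCC=P(c1ccccc1)(c1ccccc1)c1ccccc1
F6 | step 4 | (15Z)-30-hydroxytriacont-15-enoic acid | OC(=O)CCCCCCCCCCCCC/C=C\CCCCCCCCCCCCCCO
F7 | step 4 | (15Z)-30-hydroxytriacont-15-enoic 2,4,6-trichlorobenzoic anhydride | OCCCCCCCCCCCCCC/C=C\CCCCCCCCCCCCCC(=O)OC(=O)c1c(Cl)cc(Cl)cc1Cl
F8 | step 4 | (15Z)-triacont-15-en-30-olide | O=C1CCCCCCCCCCCCC/C=C\CCCCCCCCCCCCCCO1
F9 | step 3 | triethylammonium cyclopentadecyl N-(methoxycarbonyl)sulfamate | CC[NH+](CC)CC.COC(=O)[N-]S(=O)(=O)OC1CCCCCCCCCCCCCC1
F0 | step 5 | none | none
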